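**Assumption:** the target has no stereogenic centre, so "single enantiomer" does not apply. The only stereo-element is the E-enone, which the route delivers as drawn.

## Retrosynthetic overview

1. Target 10 ⇒ global MOM removal ⇒ E-enone C=C by Claisen–Schmidt condensation of B-ring aldehyde 6 with A-ring ketone 8.
2. Aldehyde 6 ⇒ directed ortho-lithiation/formylation next to the OMe group of bis-MOM ether 5.
3. 5 ⇒ catechol 4, whose aryl–C(quaternary) bond comes from a new Pd-catalysed ortho-C–H reverse prenylation of 3-methoxycatechol with a prenyl carbonate.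
4. No ring is constructed: both benzene rings are purchased (3-methoxycatechol and 4'-hydroxyacetophenone). Bond order: Ar–CMe2 → Ar–CHO → C=C.

## Route

**Step 1**
Reactants: 1, prenol (3-methylbut-2-en-1-ol)
Product: 2, tert-butyl (3-methylbut-2-en-1-yl) carbonate
Conditions: Boc2O, Bu4NHSO4 (cat.), 30% aq NaOH, CH2Cl2, 0 °C → rt
Reagents that add atoms: di-tert-butyl dicarbonate, CC(C)(C)OC(=O)OC(=O)OC(C)(C)C
Why: Phase-transfer O-acylation of a primary allylic alcohol (carbonate formation) is routine and gives the ionisable prenyl donor.

**Step 2 (key step, new)**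
Reactants: 3, 3-methoxycatechol (3-methoxybenzene-1,2-diol); 2, tert-butyl (3-methylbut-2-en-1-yl) carbonate
Product: 4, 3-methoxy-6-(2-methylbut-3-en-2-yl)benzene-1,2-diol
Conditions: Pd2(dba)3 (2.5 mol %), 1,2-bis(diphenylphosphino)benzene (dppbz, 6 mol %), 2 (1.2 equiv, slow addition), degassed toluene, 60 °C, Ar
Reagents that add atoms: none
Why: Proposed new method: oxidative addition of reactant 2 and decarboxylation give a (dppbz)Pd(prenyl) cation and tert-butoxide, which deprotonates the catechol; the resulting O1-bound phenoxide/η1-(CH2-bound) prenyl Pd(II) complex should undergo a seven-membered 3,3'-reductive elimination (a "Pd-interrupted aromatic Claisen") that joins C6, the only unsubstituted ortho carbon of either hydroxyl, to the tertiary prenyl terminus, followed by dienone→phenol tautomerisation (by-products CO2 and t-BuOH); O-prenylation at either oxygen is reversible under Pd(0), so material funnels to the irreversible C–C product, and non-polar solvent plus a small-bite-angle diphosphine are chosen to disfavour outer-sphere (linear) attack; the closest known reaction types are Tsuji–Trost decarboxylative O-allylation of phenols, inner-sphere seven-membered reductive elimination in Pd-enolate decarboxylative allylic alkylation, and 3,3'-reductive elimination in Pd allyl–allyl coupling (which forms quaternary carbons).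

**Step 3**
Reactants: 4, 3-methoxy-6-(2-methylbut-3-en-2-yl)benzene-1,2-diol
Product: 5, 1-methoxy-2,3-bis(methoxymethoxy)-4-(2-methylbut-3-en-2-yl)benzene
Conditions: NaH (2.6 equiv), MOMCl (2.6 equiv), DMF, 0 °C → rt, Ar
Reagents that add atoms: chloromethyl methyl ether (MOMCl), COCCl
Why: Williamson-type O-alkylation of the catechol dianion (MOM protection); NaH/DMF overcomes the hindrance of the OH flanked by the tert-alkyl group.

**Step 4**
Reactants: 5, 1-methoxy-2,3-bis(methoxymethoxy)-4-(2-methylbut-3-en-2-yl)benzene
Product: 6, 2-methoxy-3,4-bis(methoxymethoxy)-5-(2-methylbut-3-en-2-yl)benzaldehyde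
Conditions: n-BuLi (1.3 equiv), TMEDA (1.3 equiv), THF, 0 °C, 2 h; then DMF (3 equiv), −78 °C → rt; aq NH4Cl
Reagents that add atoms: N,N-dimethylformamide (formyl C and O), CN(C)C=O
Why: Directed ortho metalation then formylation; both positions ortho to the OMOM groups are substituted, so the only heteroatom-directed site is ortho to OMe (as in lithiation of 1,2,3-trimethoxybenzene), and the 1,1-dimethylallyl group has no allylic hydrogens.

**Step 5**
Reactants: 7, 4'-hydroxyacetophenone
Product: 8, 1-[4-(methoxymethoxy)phenyl]ethan-1-one
Conditions: MOMCl (1.3 equiv), K2CO3, acetone, rt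
Reagents that add atoms: chloromethyl methyl ether (MOMCl), COCCl
Why: Standard phenol MOM protection (O-alkylation), which prevents phenoxide deactivation of the ketone in the aldol step.

**Step 6**
Reactants: 6, 2-methoxy-3,4-bis(methoxymethoxy)-5-(2-methylbut-3-en-2-yl)benzaldehyde; 8, 1-[4-(methoxymethoxy)phenyl]ethan-1-one
Product: 9, (E)-3-[2-methoxy-3,4-bis(methoxymethoxy)-5-(2-methylbut-3-en-2-yl)phenyl]-1-[4-(methoxymethoxy)phenyl]prop-2-en-1-one
Conditions: KOH (50% aq, 3 equiv), EtOH, rt, 16 h
Reagents that add atoms: none
Why: Claisen–Schmidt aldol condensation of a non-enolisable aldehyde with an aryl methyl ketone; E1cB dehydration gives the thermodynamically favoured E-enone, and MOM ethers and the alkene are base-stable.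

**Step 7**
Reactants: 9, (E)-3-[2-methoxy-3,4-bis(methoxymethoxy)-5-(2-methylbut-3-en-2-yl)phenyl]-1-[4-(methoxymethoxy)phenyl]prop-2-en-1-one
Product: 10, target, (E)-3-[3,4-dihydroxy-2-methoxy-5-(2-methylbut-3-en-2-yl)phenyl]-1-(4-hydroxyphenyl)prop-2-en-1-one
Conditions: 3 M aq HCl/MeOH (1:4), 45 °C, 1–2 h, degassed, N2
Reagents that add atoms: none
Why: Acid-catalysed acetal cleavage of the three aryl MOM ethers; the ring bearing the C=O has no ortho-OH, so no flavanone can form, and dilute acid at mild temperature leaves the E-enone and the 1,1-dimethylallyl group intact.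

## Compound list

1 | prenol (3-methylbut-2-en-1-ol) | CC(C)=CCO | starting material
2 | tert-butyl (3-methylbut-2-en-1-yl) carbonate | CC(C)=CCOC(=O)OC(C)(C)C | intermediate
3 | 3-methoxycatechol (3-methoxybenzene-1,2-diol) | COc1cccc(O)c1O | starting material
4 | 3-methoxy-6-(2-methylbut-3-en-2-yl)benzene-1,2-diol | C=CC(C)(C)c1ccc(OC)c(O)c1O | intermediate
5 | 1-methoxy-2,3-bis(methoxymethoxy)-4-(2-methylbut-3-en-2-yl)benzene | C=CC(C)(C)c1ccc(OC)c(OCOC)c1OCOC | intermediate
6 | 2-methoxy-3,4-bis(methoxymethoxy)-5-(2-methylbut-3-en-2-yl)benzaldehyde | C=CC(C)(C)c1cc(C=O)c(OC)c(OCOC)c1OCOC | intermediate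
7 | 4'-hydroxyacetophenone | CC(=O)c1ccc(O)cc1 | starting material
8 | 1-[4-(methoxymethoxy)phenyl]ethan-1-one | CC(=O)c1ccc(OCOC)cc1 | intermediate
9 | (E)-3-[2-methoxy-3,4-bis(methoxymethoxy)-5-(2-methylbut-3-en-2-yl)phenyl]-1-[4-(methoxymethoxy)phenyl]prop-2-en-1-one | C=CC(C)(C)c1cc(/C=C/C(=O)c2ccc(OCOC)cc2)c(OC)c(OCOC)c1OCOC | intermediate
10 | (E)-3-[3,4-dihydroxy-2-methoxy-5-(2-methylbut-3-en-2-yl)phenyl]-1-(4-hydroxyphenyl)prop-2-en-1-one | C=CC(C)(C)c1cc(/C=C/C(=O)c2ccc(O)cc2)c(OC)c(O)c1O | target

## Summary

**Total steps:** 7.
**Longest linear sequence:** 6 steps (1 → 2 → 4 → 5 → 6 → 9 → 10); 5 steps from 3-methoxycatechol.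

**Three steps most likely to fail, each with a fallback:**

1. **Step 2 (proposed new Pd ortho-C–H reverse prenylation).** Risks are stalling at the O-prenyl ethers or outer-sphere linear/para C-prenylation. Fallback, known chemistry: classical prenyl ether/thermal aromatic Claisen on an aldehyde-bearing ring.
   - 2,3,4-Trihydroxybenzaldehyde → 3,4-O-diphenylmethylene ketal (Ph2CCl2, heat).
   - 2-O-Methylation (MeI, K2CO3), then ketal hydrolysis (AcOH/H2O).
   - Selective 4-O-prenylation (prenyl bromide, NaHCO3, DMF; the OH para to CHO is the most acidic).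
   - Thermal [3,3] rearrangement (PhNEt2, about 190 °C) to 3,4-dihydroxy-2-methoxy-5-(2-methylbut-3-en-2-yl)benzaldehyde.
   - MOMCl/NaH to rejoin at 6. This also bypasses Step 4.

2. **Step 4 (directed lithiation/formylation).** Risks are sluggish deprotonation next to a single OMe director or a wrong-site mixture. Fallback: switch from coordination-directed deprotonation to electrophilic halogenation. Brominate 5 with NBS (MeCN, 0 °C) at the ring CH that is ortho to OMe and para to an OMOM, which is both the less hindered and the more activated site. Then Br–Li exchange (n-BuLi, −78 °C) and DMF gives 6.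

3. **Step 7 (global acidic MOM removal).** Risks are acid-promoted cyclisation of the phenol onto the 1,1-dimethylallyl alkene (dihydrobenzofuran) or catechol oxidation. Fallback: change the protecting-group class to SEM ethers (SEMCl/NaH in Steps 3 and 5; compatible with lithiation and KOH) and unmask with fluoride (TBAF, DMPU, 60 °C), so the end game uses no Brønsted acid.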